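**Plan**

- Retrosynthesis cuts, in order: the C1–C3 bond shared by a cyclopropane and a nine-membered ring (C2 inserted as a cyclopropane CH2); then C6–C7 with the lactone C–O bond (chromium allylation); then C1–C2 and C1–C3 (Kulinkovich union of an ester and a terminal alkene); then C7–C11 (Baylis–Hillman), C4–C5 (crotylboration) and C9–C10 (pyruvate aldol).
- Forward order of rings: cyclopropanol first, then the nine-membered carbocycle and the γ-lactone in one closure, then the ten-membered ring by opening the bond common to the three- and nine-membered rings.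
- Enabling feature: the C1 ketone sits between the fully substituted C10 and the C2=C3 alkene of the ten-membered ring, so C2 can be carried as the methylene of a 1-siloxybicyclo[7.1.0]decane; oxidative opening then gives ketone, E-alkene and ring size together.
- Stereochemistry: C10 from a copper–bisoxazoline aldol, C8 from C10 (1,3-syn reduction), C4 and C5 from an Ipc crotylborane, C6 and C7 in the ring closure; the two cyclopropane centres are temporary.

Key step: step 15

Remark on numbering: locants follow the ten-membered ring. C1 is the ketone, C2=C3 the alkene, C4 carries methyl C15, C5 the free OH, C6 the lactone oxygen, C7 the ring fusion, C8 the angelate, C9 is CH2, C10 carries methyl C14 and the acetate; C11–C13 are the methylene-lactone carbons.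

Assumption: the Kulinkovich step is taken to give both cis-cyclopropanol diastereomers. Compounds 14–26 are carried as that pair and their SMILES show one of them, because C1 and C3 stop being stereocentres in step 15.

Step 1
Reactants: 1 1,1-dimethoxypropan-2-one
Product: 2 [(3,3-dimethoxyprop-1-en-2-yl)oxy]trimethylsilane
Conditions: LiN(i-Pr)2, THF, −78 °C; Me3SiCl
Reagents that add atoms: chlorotrimethylsilane, C[Si](C)(C)Cl
Why: Kinetic deprotonation at the methyl group (the acetal C–H is hindered and would give a destabilised dialkoxy enolate) and O-silylation give the terminal silyl enol ether (silyl enol ether formation).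

Step 2
Reactants: 2 silyl enol ether; 3 methyl pyruvate
Product: 5 methyl (2S)-2-hydroxy-5,5-dimethoxy-2-methyl-4-oxopentanoate, via trimethylsilyl ether 4 (not isolated)
Conditions: Cu(OTf)2 (10 mol %), (S,S)-t-Bu-box, THF, −78 °C; then 1 M HCl
Reagents that add atoms: none
Why: Catalytic enantioselective Mukaiyama aldol addition to a pyruvate ester: the pyruvate chelates divalent copper through both carbonyls and the tert-butyl groups of the ligand leave one face open, which should set the tertiary carbinol C10 as (S); aqueous acid then cleaves the silyl ether 4.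

Step 3
Reactants: 5 β-hydroxy ketone
Product: 6 methyl (2S,4R)-2,4-dihydroxy-5,5-dimethoxy-2-methylpentanoate
Conditions: Et2BOMe, NaBH4, THF/MeOH (4:1), −78 °C; then AcOH, MeOH co-evaporation
Reagents that add atoms: none
Why: Narasaka–Prasad reduction: hydride attacks the six-membered boron chelate of the β-hydroxy ketone axially, setting C8 syn to the C10 hydroxyl.

Step 4
Reactants: 6 syn-1,3-diol
Product: 7 methyl (4S,6R)-6-(dimethoxymethyl)-2,2,4-trimethyl-1,3-dioxane-4-carboxylate
Conditions: Me2C(OMe)2, PPTS, CH2Cl2, rt
Reagents that add atoms: 2,2-dimethoxypropane, COC(C)(C)OC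
Why: Acid-catalysed transketalisation of the syn-1,3-diol to the chair 1,3-dioxane; the aldehyde dimethyl acetal stays in the presence of excess 2,2-dimethoxypropane and no stereocentre changes.

Step 5
Reactants: 8 2-(benzyloxy)acetaldehyde; 9 (E)-but-2-ene
Product: 12 (2S,3S)-1-(benzyloxy)-3-methylpent-4-en-2-ol, via crotylborane 10 (not isolated), via borinate 11 (not isolated)
Conditions: n-BuLi, KOt-Bu, THF, −78 to −45 °C; (−)-Ipc2BOMe, −78 °C; BF3·OEt2; 8, −78 °C; then NaOH, H2O2
Reagents that add atoms: none
Why: Brown crotylboration: the (E)-crotylborane reacts through a chair Zimmerman–Traxler transition state (C4/C5 anti), and the isopinocampheyl groups from (+)-α-pinene should direct attack to the Si face of the aldehyde (C5 S, reagent control).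

Step 6
Reactants: 12 homoallylic alcohol
Product: 13 {[(2S,3S)-1-(benzyloxy)-3-methylpent-4-en-2-yl]oxy}(tert-butyl)dimethylsilane
Conditions: TBSCl, imidazole, DMF, rt
Reagents that add atoms: tert-butyldimethylsilyl chloride, CC(C)(C)[Si](C)(C)Cl
Why: Standard silyl ether formation at the secondary alcohol; no stereocentre is touched.

Step 7
Reactants: 7 dioxane ester; 13 terminal alkene
Product: 14 cis-cyclopropanol, 1-[(4S,6R)-6-(dimethoxymethyl)-2,2,4-trimethyl-1,3-dioxan-4-yl]-2-[(2S,3S)-4-(benzyloxy)-3-(tert-butyldimethylsilyloxy)butan-2-yl]cyclopropan-1-ol, the two carbon substituents cis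
Conditions: ClTi(Oi-Pr)3 (1.2 equiv), c-C6H11MgCl (4.5 equiv, added over 2 h), THF, rt
Reagents that add atoms: none
Why: Kulinkovich hydroxycyclopropanation in its olefin-exchange variant: the titanacyclopropane formed from the Grignard reagent and tetravalent titanium exchanges cyclohexene for the terminal alkene of 13, inserts the ester carbonyl of 7 and closes to the cyclopropanol with the two alkyl groups cis (the usual Kulinkovich diastereoselectivity); both faces react, which does no harm because C1 and C3 lose their stereochemistry in step 15.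

Step 8
Reactants: 14 benzyl ether
Product: 15 primary alcohol (C6–OH) with free cyclopropanol, otherwise as 14
Conditions: H2 (1 atm), Pd(OH)2/C, EtOAc, rt
Reagents that add atoms: none
Why: Hydrogenolysis of the benzyl ether; no alkene is present at this stage, and the silyl ether, the acetals and the cyclopropanol should be inert under neutral conditions.

Step 9
Reactants: 15 diol
Product: 18 C7 aldehyde carrying triethylsilyl ethers at the cyclopropanol oxygen and at C6–O, via bis-silyl acetal 16 (not isolated), via collidinium salt 17 (not isolated)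
Conditions: TESOTf (4 equiv), 2,4,6-collidine (6 equiv), CH2Cl2, −78 to 0 °C; then H2O
Reagents that add atoms: triethylsilyl trifluoromethanesulfonate, CC[Si](CC)(CC)OS(=O)(=O)C(F)(F)F; water, O
Why: Silylation of both hydroxyls followed by chemoselective acetal cleavage of the Fujioka–Kita type: the silyl triflate ionises only the aldehyde-derived dimethyl acetal (the acetonide is a ketal and stays), collidine traps the oxocarbenium ion as a pyridinium salt and water releases the aldehyde without epimerising C8.

Step 10
Reactants: 18 aldehyde; 19 methyl acrylate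
Product: 20 Baylis–Hillman adduct, methyl 2-[hydroxy(dioxanyl)methyl]acrylate (C7 carbinol as a mixture of epimers)
Conditions: DABCO (1 equiv), methyl acrylate (neat, 10 equiv), rt, 4 d
Reagents that add atoms: none
Why: Morita–Baylis–Hillman reaction of the reactive α-alkoxy aldehyde; the new C7 carbinol centre is formed unselectively and is erased in step 11.

Step 11
Reactants: 20 Baylis–Hillman adduct
Product: 22 methyl (Z)-2-(bromomethyl)-3-(dioxanyl)acrylate, via mesylate 21 (not isolated)
Conditions: MsCl, Et3N, CH2Cl2, −20 °C; then LiBr, THF, 0 °C to rt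
Reagents that add atoms: lithium bromide, [Li+].[Br-]
Why: Mesylation and SN2′ displacement by bromide give the thermodynamically preferred (Z)-2-(bromomethyl)-2-enoate (allylic transposition of a Baylis–Hillman adduct), removing the C7 carbinol centre.

Step 12
Reactants: 22 allylic bromide
Product: 23 primary alcohol (C6–OH), tertiary cyclopropyl TES ether and secondary TBS ether retained
Conditions: HF·pyridine, pyridine, THF, 0 °C
Reagents that add atoms: none
Why: Buffered HF·pyridine should cleave the unhindered primary triethylsilyl ether much faster than the tertiary cyclopropyl TES ether and the secondary TBS ether (steric differentiation of silyl ethers).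

Step 13
Reactants: 23 primary alcohol
Product: 24 C6 aldehyde bearing the allylic bromide
Conditions: Dess–Martin periodinane, NaHCO3, CH2Cl2, 0 °C to rt
Reagents that add atoms: none
Why: Buffered Dess–Martin oxidation should give the α-siloxy aldehyde without epimerising C5 and without touching the allylic bromide or the siloxycyclopropane.

Step 14
Reactants: 24 bromo aldehyde
Product: 26 nine-membered carbocycle with fused cyclopropane (bicyclo[7.1.0]decane core), trans-fused α-methylene-γ-lactone at C6/C7, C8/C10 acetonide, C5–OTBS and C1–OTES, via chromium alkoxide 25 (not isolated)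
Conditions: CrCl2 (10 equiv), THF, rt, slow addition of 24 (final 2 mM)
Reagents that add atoms: none
Why: Intramolecular Nozaki–Hiyama–Kishi (Barbier-type) allylation followed by lactonisation: divalent chromium inserts into the allylic bromide, the 2-(methoxycarbonyl)allyl unit adds through C7 to the C6 aldehyde in a six-membered chair, and the alkoxide closes the lactone; the forming nine-membered ring should hold both ring arms (C5 and C8) pseudo-equatorial and so give the trans lactone, with the face set by the C8 acetonide centre (attack anti to C9 with H-8 eclipsing the allyl unit), giving C6 and C7 as in the target.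

Step 15
Reactants: 26 siloxycyclopropane
Product: 28 ten-membered (E)-2-en-1-one with the trans-fused methylene lactone, C8/C10 acetonide and C5–OTBS, via β-chloroketone 27 (not isolated)
Conditions: FeCl3 (2.5 equiv), DMF, 0 °C to rt; then Et3N, CH2Cl2, rt
Reagents that add atoms: none
Why: Trivalent iron cleaves the triethylsilyl ether and oxidises the iron cyclopropoxide by one electron; the cyclopropoxy radical undergoes β-scission of the C1–C3 bond shared by the three- and nine-membered rings, because this releases ring strain and gives the secondary C3 radical instead of the primary C2 radical, and chlorine-atom transfer from a second FeCl3 traps C3 as the β-chloroketone. Triethylamine then eliminates HCl by E1cB to the conjugated enone. The closest known reaction type is the Ito–Saegusa FeCl3 ring enlargement of 1-siloxybicyclo[n.1.0]alkanes to 2-cycloalkenones. No ring is closed: the ten-membered carbocycle arises from the nine-membered one by opening the fused cyclopropane, and the former cyclopropane methylene enters the ring as C2. No stereocentre is created; C1 and C3 lose theirs, so both diastereomers of 26 converge, and the alkene geometry is set in the elimination, where the E isomer avoids the A(1,3) clash between the C10 substituents and C4 that a Z-enone would suffer. The step needs internal rather than external bond cleavage (secured by radical stability), chlorine transfer faster than addition of the C3 radical to the methylene lactone (a slow seven-membered closure), and survival of the acetonide and TBS ether (anhydrous FeCl3 in DMF at 0 °C).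

Step 16
Reactants: 28 acetonide
Product: 29 C8,C10-diol of the ten-membered enone lactone (C5–OTBS)
Conditions: AcOH/THF/H2O (3:1:1), 45 °C
Reagents that add atoms: none
Why: Mild aqueous acid hydrolyses the 1,3-dioxane ketal while the secondary TBS ether, the enone and the lactone should survive (acetal hydrolysis); no stereocentre is affected.

Step 17
Reactants: 29 diol; 30 angelic acid
Product: 32 C8 angelate with free tertiary C10–OH, via mixed anhydride 31 (not isolated)
Conditions: 2,4,6-Cl3C6H2COCl, Et3N, toluene, rt; then 29, 80 °C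
Reagents that add atoms: none
Why: Yamaguchi-type esterification through the mixed anhydride acylates the secondary C8 hydroxyl and leaves the tertiary C10 hydroxyl; these DMAP-free conditions are the usual way to introduce an angelate without Z-to-E isomerisation to the tiglate.

Step 18
Reactants: 32 tertiary alcohol
Product: 33 C10 acetate, C8 angelate, C5–OTBS
Conditions: Ac2O, DMAP, Et3N, CH2Cl2, 40 °C
Reagents that add atoms: acetic anhydride, CC(=O)OC(C)=O
Why: DMAP-catalysed acetylation of the remaining tertiary α-ketol hydroxyl (nucleophilic catalysis); C10 cannot epimerise.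

Step 19
Reactants: 33 TBS ether
Product: 34 target
Conditions: HF·pyridine, THF, 0 °C to rt
Reagents that add atoms: none
Why: Fluoride cleavage of the secondary TBS ether under slightly acidic, non-basic conditions that should spare both esters, the enone and the methylene lactone, liberating the C5 hydroxyl (desilylation).

**Compound list**

1 | 1,1-dimethoxypropan-2-one | CC(=O)C(OC)OC | starting material
2 | [(3,3-dimethoxyprop-1-en-2-yl)oxy]trimethylsilane | C=C(O[Si](C)(C)C)C(OC)OC | intermediate
3 | methyl pyruvate | COC(=O)C(C)=O | starting material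
4 | methyl (2S)-5,5-dimethoxy-2-methyl-4-oxo-2-[(trimethylsilyl)oxy]pentanoate (not isolated) | COC(=O)[C@@](C)(O[Si](C)(C)C)CC(=O)C(OC)OC | intermediate
5 | methyl (2S)-2-hydroxy-5,5-dimethoxy-2-methyl-4-oxopentanoate | COC(=O)[C@@](C)(O)CC(=O)C(OC)OC | intermediate
6 | methyl (2S,4R)-2,4-dihydroxy-5,5-dimethoxy-2-methylpentanoate | COC(=O)[C@@](C)(O)C[C@@H](O)C(OC)OC | intermediate
7 | methyl (4S,6R)-6-(dimethoxymethyl)-2,2,4-trimethyl-1,3-dioxane-4-carboxylate | COC(=O)[C@]1(C)C[C@H](C(OC)OC)OC(C)(C)O1 | intermediate
8 | 2-(benzyloxy)acetaldehyde | O=CCOCc1ccccc1 | starting material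
9 | (E)-but-2-ene | C/C=C/C | starting material
10 | (E)-crotyl-diisopinocampheylborane from (+)-α-pinene (not isolated) | C/C=C/CB([C@@H]1C[C@@H]2C[C@H]([C@H]1C)C2(C)C)[C@@H]1C[C@@H]2C[C@H]([C@H]1C)C2(C)C | intermediate
11 | diisopinocampheylborinate of 12 (not isolated) | C=C[C@H](C)[C@H](OB([C@@H]1C[C@@H]2C[C@H]([C@H]1C)C2(C)C)[C@@H]1C[C@@H]2C[C@H]([C@H]1C)C2(C)C)COCc1ccccc1 | intermediate
12 | (2S,3S)-1-(benzyloxy)-3-methylpent-4-en-2-ol | C=C[C@H](C)[C@H](O)COCc1ccccc1 | intermediate
13 | {[(2S,3S)-1-(benzyloxy)-3-methylpent-4-en-2-yl]oxy}(tert-butyl)dimethylsilane | C=C[C@H](C)[C@H](O[Si](C)(C)C(C)(C)C)COCc1ccccc1 | intermediate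
14 | cis-cyclopropanol from 7 and 13 (C6–OBn, C5–OTBS, C7 dimethyl acetal, C8/C10 acetonide; one of two cis diastereomers shown) | O[C@@]1(C[C@H]1[C@H](C)[C@H](O[Si](C)(C)C(C)(C)C)COCc1ccccc1)[C@]2(C)C[C@H](C(OC)OC)OC(C)(C)O2 | intermediate
15 | cyclopropanol with free C6–OH | O[C@@]1(C[C@H]1[C@H](C)[C@H](O[Si](C)(C)C(C)(C)C)CO)[C@]2(C)C[C@H](C(OC)OC)OC(C)(C)O2 | intermediate
16 | bis(triethylsilyl) ether of 15, dimethyl acetal intact (not isolated) | CC[Si](CC)(CC)O[C@@]1(C[C@H]1[C@H](C)[C@H](O[Si](C)(C)C(C)(C)C)CO[Si](CC)(CC)CC)[C@]2(C)C[C@H](C(OC)OC)OC(C)(C)O2 | intermediate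
17 | N-(1-methoxyalkyl)-2,4,6-trimethylpyridinium triflate at C7 (not isolated; C7 configuration undefined) | CC[Si](CC)(CC)O[C@@]1(C[C@H]1[C@H](C)[C@H](O[Si](C)(C)C(C)(C)C)CO[Si](CC)(CC)CC)[C@]2(C)C[C@H](C(OC)[n+]3c(C)cc(C)cc3C)OC(C)(C)O2.[O-]S(=O)(=O)C(F)(F)F | intermediate
18 | C7 aldehyde, bis-TES ether | CC[Si](CC)(CC)O[C@@]1(C[C@H]1[C@H](C)[C@H](O[Si](C)(C)C(C)(C)C)CO[Si](CC)(CC)CC)[C@]2(C)C[C@H](C=O)OC(C)(C)O2 | intermediate
19 | methyl acrylate | C=CC(=O)OC | starting material
20 | Baylis–Hillman adduct (C7 carbinol epimers) | CC[Si](CC)(CC)O[C@@]1(C[C@H]1[C@H](C)[C@H](O[Si](C)(C)C(C)(C)C)CO[Si](CC)(CC)CC)[C@]2(C)C[C@H](C(O)C(=C)C(=O)OC)OC(C)(C)O2 | intermediate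
21 | C7 mesylate of 20 (not isolated) | CC[Si](CC)(CC)O[C@@]1(C[C@H]1[C@H](C)[C@H](O[Si](C)(C)C(C)(C)C)CO[Si](CC)(CC)CC)[C@]2(C)C[C@H](C(OS(C)(=O)=O)C(=C)C(=O)OC)OC(C)(C)O2 | intermediate
22 | (Z)-2-(bromomethyl)-2-enoate, C6–OTES | CC[Si](CC)(CC)O[C@@]1(C[C@H]1[C@H](C)[C@H](O[Si](C)(C)C(C)(C)C)CO[Si](CC)(CC)CC)[C@]2(C)C[C@H](/C=C(\CBr)C(=O)OC)OC(C)(C)O2 | intermediate
23 | (Z)-2-(bromomethyl)-2-enoate, C6–OH | CC[Si](CC)(CC)O[C@@]1(C[C@H]1[C@H](C)[C@H](O[Si](C)(C)C(C)(C)C)CO)[C@]2(C)C[C@H](/C=C(\CBr)C(=O)OC)OC(C)(C)O2 | intermediate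
24 | C6 aldehyde with the allylic bromide | CC[Si](CC)(CC)O[C@@]1(C[C@H]1[C@H](C)[C@H](O[Si](C)(C)C(C)(C)C)C=O)[C@]2(C)C[C@H](/C=C(\CBr)C(=O)OC)OC(C)(C)O2 | intermediate
25 | nine-membered-ring homoallylic alkoxide of trivalent chromium, methyl ester (not isolated) | C=C(C(=O)OC)[C@H]1[C@H](O[Cr](Cl)Cl)[C@@H](O[Si](C)(C)C(C)(C)C)[C@@H](C)[C@@H]2C[C@]2(O[Si](CC)(CC)CC)[C@]3(C)C[C@H]1OC(C)(C)O3 | intermediate
26 | nine-membered carbocycle with fused siloxycyclopropane and trans-fused α-methylene-γ-lactone | C=C1C(=O)O[C@@H]2[C@@H](O[Si](C)(C)C(C)(C)C)[C@@H](C)[C@@H]3C[C@]3(O[Si](CC)(CC)CC)[C@]4(C)C[C@@H](OC(C)(C)O4)[C@@H]12 | intermediate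
27 | ten-membered 3-chloro ketone (not isolated; C3 configuration undefined) | C=C1C(=O)O[C@@H]2[C@@H](O[Si](C)(C)C(C)(C)C)[C@@H](C)C(Cl)CC(=O)[C@]3(C)C[C@@H](OC(C)(C)O3)[C@@H]12 | intermediate
28 | ten-membered (E)-enone, C8/C10 acetonide, C5–OTBS | C=C1C(=O)O[C@@H]2[C@@H](O[Si](C)(C)C(C)(C)C)[C@@H](C)/C=C/C(=O)[C@]3(C)C[C@@H](OC(C)(C)O3)[C@@H]12 | intermediate
29 | C8,C10-diol, C5–OTBS | C=C1C(=O)O[C@@H]2[C@@H](O[Si](C)(C)C(C)(C)C)[C@@H](C)/C=C/C(=O)[C@@](C)(O)C[C@@H](O)[C@@H]12 | intermediate
30 | angelic acid, (Z)-2-methylbut-2-enoic acid | C/C=C(/C)C(=O)O | starting material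
31 | angelic 2,4,6-trichlorobenzoic anhydride (not isolated) | C/C=C(/C)C(=O)OC(=O)c1c(Cl)cc(Cl)cc1Cl | intermediate
32 | C8 angelate, C10–OH, C5–OTBS | C=C1C(=O)O[C@@H]2[C@@H](O[Si](C)(C)C(C)(C)C)[C@@H](C)/C=C/C(=O)[C@@](C)(O)C[C@@H](OC(=O)/C(C)=C\C)[C@@H]12 | intermediate
33 | C10 acetate, C8 angelate, C5–OTBS | C=C1C(=O)O[C@@H]2[C@@H](O[Si](C)(C)C(C)(C)C)[C@@H](C)/C=C/C(=O)[C@@](C)(OC(C)=O)C[C@@H](OC(=O)/C(C)=C\C)[C@@H]12 | intermediate
34 | CNP0259154.2 | C=C1C(=O)O[C@@H]2[C@@H](O)[C@@H](C)/C=C/C(=O)[C@@](C)(OC(C)=O)C[C@@H](OC(=O)/C(C)=C\C)[C@@H]12 | target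

**Totals**

Total step count: 19. Longest linear sequence: 17 steps (steps 1–4 and 7–19).

**Steps most likely to fail**

Step 14. The risk is the facial selectivity of the ring closure. An α-siloxy aldehyde prefers Felkin–Anh addition (C5/C6 anti), and 2-(alkoxycarbonyl)allyl chromium reagents tend to add syn in open-chain cases; together these would give the C6 epimer with a cis-fused lactone. Slow nine-membered closure could also lead to dimers. The fallback accepts that epimer and corrects it: it sets out from 24, where the same CrCl2 closure would give the C6-epimeric cis-fused lactone F1. Opening of F1 with LiOH in THF/water at 0 °C gives the hydroxy acid F2, which after careful acidification is relactonised at once under Mitsunobu conditions (PPh3, DIAD, toluene). Inversion at C6 turns C5/C6 anti into syn and the cis lactone into the trans lactone, so the fallback returns to the route at 26.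

Step 15. The risks are incomplete E-selectivity in the base-induced elimination and side reactions of the chloroketone. The fallback separates ring expansion from alkene formation and sets out from 26. HF·pyridine in THF frees the cyclopropanol F3. Oxidative radical opening in the presence of a hydrogen donor (manganese tris(picolinate), Mn(pic)3, with Bu3SnH added slowly, DMF, 0 °C) gives the saturated ten-membered ketone F4 by the same internal-bond scission. TMSOTf/Et3N gives the only possible silyl enol ether F5, because C10 carries no hydrogen. Saegusa–Ito oxidation with Pd(OAc)2 in MeCN then forms the enone by syn β-hydride elimination and comes back to the route at 28.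

Step 7. The risk is low conversion in the olefin-exchange Kulinkovich reaction, because the ester of 7 sits on a fully substituted carbon and the alkene of 13 is branched at the allylic position. The fallback uses the classical Grignard-based Kulinkovich reaction and sets out from 13. Hydroboration with 9-BBN and oxidation (NaOH, H2O2) give the primary alcohol F6; CBr4/PPh3 gives the bromide F7; magnesium in THF gives the Grignard reagent F8. Slow addition of F8 (2.2 equiv) to ester 7 and Ti(Oi-Pr)4 in THF generates the substituted titanacyclopropane directly from the Grignard reagent and delivers the same cis-cyclopropanol, returning to the route at 14.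

**Further compounds**

F1 | step 14 | C6-epimeric, cis-fused lactone | C=C1C(=O)O[C@H]2[C@@H](O[Si](C)(C)C(C)(C)C)[C@@H](C)[C@@H]3C[C@]3(O[Si](CC)(CC)CC)[C@]4(C)C[C@@H](OC(C)(C)O4)[C@@H]12
F2 | step 14 | hydroxy acid from F1 | C=C(C(=O)O)[C@H]1[C@@H](O)[C@@H](O[Si](C)(C)C(C)(C)C)[C@@H](C)[C@@H]2C[C@]2(O[Si](CC)(CC)CC)[C@]3(C)C[C@H]1OC(C)(C)O3
F3 | step 15 | free cyclopropanol from 26 | C=C1C(=O)O[C@@H]2[C@@H](O[Si](C)(C)C(C)(C)C)[C@@H](C)[C@@H]3C[C@]3(O)[C@]4(C)C[C@@H](OC(C)(C)O4)[C@@H]12
F4 | step 15 | saturated ten-membered ketone | C=C1C(=O)O[C@@H]2[C@@H](O[Si](C)(C)C(C)(C)C)[C@@H](C)CCC(=O)[C@]3(C)C[C@@H](OC(C)(C)O3)[C@@H]12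
F5 | step 15 | trimethylsilyl enol ether of F4 | C=C1C(=O)O[C@@H]2[C@@H](O[Si](C)(C)C(C)(C)C)[C@@H](C)C/C=C(/O[Si](C)(C)C)[C@]3(C)C[C@@H](OC(C)(C)O3)[C@@H]12
F6 | step 7 | (3S,4S)-5-(benzyloxy)-4-(tert-butyldimethylsilyloxy)-3-methylpentan-1-ol | OCC[C@H](C)[C@H](O[Si](C)(C)C(C)(C)C)COCc1ccccc1
F7 | step 7 | primary bromide from F6 | BrCC[C@H](C)[C@H](O[Si](C)(C)C(C)(C)C)COCc1ccccc1
F8 | step 7 | Grignard reagent from F7 | Br[Mg]CC[C@H](C)[C@H](O[Si](C)(C)C(C)(C)C)COCc1ccccc1
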